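# Pestalone C by aryne insertion into a ring A carboxylate

Numbering used throughout: ring A has C1 (bears the ketone carbon), C2 (CHO), C3 and C5 (OH), C4 (H), C6 (prenyl). Ring B has C1' (bears the ketone carbon), C2' and C6' (OH), C3' (H), C4' (CH3), C5' (Br).

## The problem

Pestalone C 21 is a benzophenone whose carbonyl carbon is flanked by four ortho substituents: formyl at C2 and prenyl at C6 on ring A, and hydroxyls at C2' and C6' on ring B. The central task is to join two crowded arenes through one carbon that should already be at the ketone oxidation level, because redox adjustment beside the ortho formyl group risks collapse to lactols and lactones. Ring A carries five different substituents in fixed order, and ring B is a 2,6-dihydroxy-4-methylphenyl unit whose symmetry is broken only by bromine at C5'. The molecule has no stereocentre and its alkene bears two identical methyl groups, so the whole problem is one of regiochemistry and nothing can be relayed stereochemically. Several groups restrict the reagents: the prenyl alkene beside the C5 hydroxyl cyclises to a chroman in strong acid and reacts with electrophilic halogen and oxidants, the free aldehyde does not tolerate base or nucleophiles, and the aryl bromide excludes alkyllithium reagents. A carboxylic acid next to a dimethyl acetal would lactonise, which bears on how the ring A partner is handled. The enabling feature lies in ring B: C1' bears the ketone, the adjacent C2' bears a phenolic oxygen, and C6' on the other side bears a second oxygen. This is the ortho-hydroxyaryl ketone pattern that results when a carboxylate adds to a 3-alkoxyaryne and the acyl group shifts from oxygen to the neighbouring carbon.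

## Retrosynthesis

**21 from 20.** Only protecting groups are removed: three aryl methoxymethyl (MOM) ethers and one dimethyl acetal, all acetals cleaved by the same dilute acid. Choosing MOM for every phenol and an acetal for the aldehyde keeps the endgame to one operation and avoids any base after the aldehyde is free. The forward reaction must spare the prenyl group.

**20 from 18 and 10, through aryne 19.** The cut removes C1'–C(=O) and C2'–O together. The neighbouring cuts are weaker. Addition of a metalated ring B to a formyl group on ring A needs a later oxidation next to the masked C2 formyl group, and an organolithium on a ring that carries bromine. Friedel–Crafts or Fries acylation of a resorcinol gives no positional control and needs a strong Lewis acid. The aryne route delivers the ketone at its final oxidation level from a carboxylate, with CsF as the only reagent. The precursors are two stable arenes: the sodium carboxylate 18 and the silyl triflate 10. The forward step needs oxygen to add at C2' (remote from the C6' MOM ether) and the acyl shift to the C1' anion to beat proton capture. Bromine is placed at C5', next to the MOM-bearing carbon and away from the aryne bond, so that one substituent alone polarises the aryne.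

**18 from 17, and 17 from 16.** The carboxylate 18 comes from the methyl ester 17 by removal of the O-methyl group. The free acid is deliberately never formed, because it would lactonise onto the neighbouring acetal carbon, and the carboxylate is the species that adds to the aryne anyway. The C6–prenyl bond is cut back to the aryl bromide 16 and the prenyl tin reagent Bu3SnCH2CH=CMe2. This is preferred over direct C-prenylation of a resorcinol, which would favour C4, and over Claisen chemistry, which delivers the reversed allyl unit.

**16 from 11 via 15, 14 and 13.** The acetal and MOM ethers are removed retrosynthetically (16 to 15 to 14), then the C6–Br and C2–CHO bonds are cut. Both positions are the electronically preferred ones of a 5-substituted resorcinol, each ortho to one hydroxyl and para to the other. Two successive electrophilic substitutions on symmetric methyl 3,5-dihydroxybenzoate 11 therefore place the formyl group, giving 13, and then the bromine, giving 14, without blocking groups. The order matters: formylation first, on the symmetric ester, leaves only one para-activated position for bromine.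

**10 from 5 via 8.** The triflate and the C1'–Si bond are traced to the N-isopropyl carbamate 5. The carbamate directs metalation to C1', between its own oxygen and the MOM oxygen, to give 8. It is later cleaved by mild base in the same flask as the triflation, through phenol 9. Because bromine is already present, the metalation uses LiN(iPr)2 with the chlorosilane present in the flask, not an alkyllithium.

**5 from 1 via 4 and 2.** Phenol 4 needs bromine ortho to the MOM-bearing oxygen and para to the free hydroxyl. Bromination of an orcinol monoether would not distinguish the two candidate positions. The C2'–O bond is therefore cut instead. Iridium-catalysed C–H borylation of the MOM ether 2 of commercial 2-bromo-3-methylphenol 1 can only occur at the one unhindered ring position, and oxidation of boronate 3 gives 4 as a single regioisomer.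

## Roads not taken

Alternative 1: Danheiser benzannulation builds ring B on a siloxyalkyne.

- Cut: C1'–C2', C2'–C3' and C5'–C6' of ring B.
- Forward step: heating 3-methylcyclobut-2-en-1-one A1 with the ring A propargylic siloxyalkyne A2 should give the diarylmethanol silyl ether A3, with ring B as a resorcinol monosilyl ether. The sequence is four-electron electrocyclic opening of A1, cycloaddition with the alkyne of A2, and six-electron closure.
- Merits: the most crowded bond of the target is already in place in A2, where the future ring B is still a slim alkyne carbon, so this road is better than the chosen plan on steric grounds. A1 is a small ketone, and the two ring B oxygens of A3 emerge differentiated without extra steps.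
- Weak points: ring B, which is almost a commercial arene, is built atom by atom. Bromine must be introduced after the annulation, in competition with C4 of ring A (between two ethers) and with the prenyl alkene. Both benzylic carbons of A3 are at the alcohol level, so two oxidations are needed on a 1,4-diol relationship that tends to cyclise. A2 itself requires a long sequence.
- Comparison: against the steric advantage, the chosen plan offers bromine fixed before coupling, both carbonyls at the right oxidation level, and one step from the key product to 21.

Alternative 2: Biomimetic aldol folding of a polycarbonyl chain into ring A.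

- Cut: the ring A bond between the ester-bearing carbon and the aroyl-bearing carbon (C1–C2 in the numbering used here).
- Forward step: mild base should make the methylene between the ester and the first ketone of the tetraoxo ester A4 attack the ketone next to the aroyl carbonyl, and dehydration and enolisation should give the methyl resorcylate A5.
- Merits: the ketone carbon is attached to ring B from the start, so no hindered union of two arenes is needed. Ring B keeps two identical MOM ethers and its bromine. In these respects it is at least as good as the chosen plan.
- Weak points: A4 contains a 1,2-dicarbonyl unit and three further carbonyls, is hard to make and to keep, and has several competing modes of cyclisation (attack on the other ketones, Claisen closure). A5 carries an ester where the aldehyde belongs, and this hindered, hydrogen-bonded ester must be reduced to the aldehyde level next to a diaryl ketone.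
- Comparison: the chosen plan relies on two robust aromatic building blocks and a single bond-forming event whose regiochemistry is set by one substituent.

Alternative 3: Diels–Alder of a bis(silyloxy)diene builds ring A.

- Cut: C1–C6 and C2–C3 of ring A.
- Forward step: the prenylated 1-methoxy-1,3-bis(trimethylsilyloxy)diene A6 should add to the ring B alkynoate A7, and the adduct should aromatise by elimination of its methoxy group to the resorcylate A8.
- Merits: convergent. The bond to ring B is made earlier, in the assembly of A7, by addition of an alkynyl anion to a formyl group, which is easier than acyl transfer to a shielded ester. Ring A regiochemistry follows from the polarity of A6 and A7.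
- Weak points: A6 is substituted at its reacting terminus, and the alkyne carbon of A7 that it must attack carries a bulky silyloxy(aryl)methyl group. A8 again has an ester in place of the aldehyde and an alcohol in place of the ketone. Once the carbinol is unmasked next to the ester, lactonisation is expected, so at least two redox steps and careful ordering follow.
- Comparison: the chosen plan needs no redox step after the key step. In exchange it accepts a more demanding acyl transfer.

Key step: step 12

Remark on the chemistry: the ring A acid is handled only as its sodium carboxylate 18, since the free acid beside the dimethyl acetal would lactonise; the carboxylate is the reacting species in the aryne step.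
Remark on materials: 2-bromo-3-methylphenol, methyl 3,5-dihydroxybenzoate and tributyl(3-methylbut-2-enyl)stannane are taken as commercial.

## Route

Step 1
Reactants: 1 2-bromo-3-methylphenol
Product: 2 2-bromo-1-(methoxymethoxy)-3-methylbenzene
Conditions: MOMCl, iPr2NEt, CH2Cl2, 0 °C to rt
Reagents that add atoms: chloromethyl methyl ether, COCCl
Why: O-alkylation of the phenol with an α-chloro ether and a hindered amine base (MOM protection); the ortho bromine does not interfere.

Step 2
Reactants: 2 2-bromo-1-(methoxymethoxy)-3-methylbenzene
Product: 4 4-bromo-3-(methoxymethoxy)-5-methylphenol, via aryl pinacol boronate 3 (not isolated)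
Conditions: [Ir(OMe)(cod)]2 (cat.), 4,4'-di-tert-butyl-2,2'-bipyridine (cat.), B2pin2, THF, 80 °C; volatiles removed; then 30% aq H2O2, NaOH, THF, 0 °C
Reagents that add atoms: hydrogen peroxide, OO (phenol oxygen); bis(pinacolato)diboron, CC1(C)OB(OC1(C)C)B1OC(C)(C)C(C)(C)O1 (boron carried only in 3)
Why: Iridium-catalysed aromatic C–H borylation is sterically controlled and should take the only ring C–H of 2 that has no ortho neighbour (para to bromine), leaving the aryl bromide untouched; NaOH/H2O2 then converts the C–B bond of 3 into C–OH at the same carbon (one-pot C–H borylation/oxidation). This fixes bromine next to the MOM-bearing oxygen without relying on a selective bromination.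

Step 3
Reactants: 4 4-bromo-3-(methoxymethoxy)-5-methylphenol
Product: 5 4-bromo-3-(methoxymethoxy)-5-methylphenyl N-isopropylcarbamate
Conditions: iPrNCO, Et3N (cat.), CH2Cl2, rt
Reagents that add atoms: isopropyl isocyanate, CC(C)N=C=O
Why: Amine-catalysed addition of a phenol to an isocyanate; the N-isopropyl carbamate is a directing group that can later be removed by mild base.

Step 4
Reactants: 5 4-bromo-3-(methoxymethoxy)-5-methylphenyl N-isopropylcarbamate
Product: 8 4-bromo-3-(methoxymethoxy)-5-methyl-2-(trimethylsilyl)phenyl N-isopropylcarbamate, via N-silyl carbamate 6 (not isolated), via N-silyl C-silyl carbamate 7 (not isolated)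
Conditions: TBSOTf, TMEDA, Et2O, 0 °C to rt; then Me3SiCl, LiN(iPr)2, THF, −78 °C; cold aq NaHSO4 work-up
Reagents that add atoms: chlorotrimethylsilane, C[Si](C)(C)Cl; tert-butyldimethylsilyl trifluoromethanesulfonate, CC(C)(C)[Si](C)(C)OS(=O)(=O)C(F)(F)F (silicon carried only in 6 and 7)
Why: Directed ortho-metalation of an O-aryl carbamate: N-silylation makes the carbamate tertiary (6), and the C1'–H between the carbamate and MOM oxygens is then acidic enough for LiN(iPr)2, as in the LiN(iPr)2 lithiation of meta-alkoxy aryl carbamates. Me3SiCl present in the flask traps the aryllithium at once, which forestalls anionic Fries shift and bromine migration, and no alkyllithium meets the aryl bromide. The brief acidic work-up removes the N-silyl group of 7.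

Step 5
Reactants: 8 4-bromo-3-(methoxymethoxy)-5-methyl-2-(trimethylsilyl)phenyl N-isopropylcarbamate
Product: 10 4-bromo-3-(methoxymethoxy)-5-methyl-2-(trimethylsilyl)phenyl trifluoromethanesulfonate, via silyl phenol 9 (not isolated)
Conditions: DBU, Et2NH, MeCN, 40 °C; then PhNTf2, rt
Reagents that add atoms: N-phenylbis(trifluoromethanesulfonimide), O=S(=O)(N(c1ccccc1)S(=O)(=O)C(F)(F)F)C(F)(F)F
Why: The N–H carbamate fragments by base-induced elimination to the phenoxide of 9 and isopropyl isocyanate, which Et2NH captures as a urea; the phenoxide is sulfonylated in the same flask. This is the established carbamate route to ortho-silylaryl triflates and is compatible with the bromide and the MOM ether.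

Step 6
Reactants: 11 methyl 3,5-dihydroxybenzoate
Product: 13 methyl 2-formyl-3,5-dihydroxybenzoate, via aryl iminium chloride 12 (not isolated)
Conditions: POCl3, DMF, MeCN, 0 °C to rt; then H2O, 50 °C
Reagents that add atoms: N,N-dimethylformamide, CN(C)C=O (formyl carbon); water, O (formyl oxygen); phosphoryl chloride, O=P(Cl)(Cl)Cl (chloride counter-ion carried only in 12)
Why: Vilsmeier–Haack formylation: the chloroiminium ion attacks a resorcinol ortho to one hydroxyl and para to the other (C2, beside the ester) in preference to the carbon between the hydroxyls, and iminium salt 12 is hydrolysed on work-up. C2 and C6 of 11 are equivalent, so one aldehyde is expected.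

Step 7
Reactants: 13 methyl 2-formyl-3,5-dihydroxybenzoate
Product: 14 methyl 2-bromo-6-formyl-3,5-dihydroxybenzoate
Conditions: NBS, MeCN, −20 to 0 °C
Reagents that add atoms: N-bromosuccinimide, O=C1CCC(=O)N1Br
Why: Electrophilic aromatic bromination at the one remaining position that is para to a hydroxyl (C6, beside the ester); 2,4-dihydroxybenzaldehydes are halogenated there and not between the two hydroxyls. One equivalent at low temperature should limit twofold bromination.

Step 8
Reactants: 14 methyl 2-bromo-6-formyl-3,5-dihydroxybenzoate
Product: 15 methyl 2-bromo-6-formyl-3,5-bis(methoxymethoxy)benzoate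
Conditions: MOMCl, iPr2NEt, CH2Cl2, 0 to 40 °C
Reagents that add atoms: chloromethyl methyl ether, COCCl
Why: Both phenols are acidified by the carbonyl groups and are alkylated under amine-base MOM protection; warming serves the hydroxyl that is hydrogen-bonded to the aldehyde.

Step 9
Reactants: 15 methyl 2-bromo-6-formyl-3,5-bis(methoxymethoxy)benzoate
Product: 16 methyl 2-bromo-6-(dimethoxymethyl)-3,5-bis(methoxymethoxy)benzoate
Conditions: HC(OMe)3, MeOH, PPTS (cat.), 40 °C; Et3N quench
Reagents that add atoms: trimethyl orthoformate, COC(OC)OC; methanol, CO
Why: Acid-catalysed acetalisation with the orthoformate as water scavenger; aryl MOM ethers tolerate the weak acid pyridinium tosylate in methanol, and a neighbouring methyl ester, unlike a free acid, cannot form a pseudo-ester.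

Step 10
Reactants: 16 methyl 2-bromo-6-(dimethoxymethyl)-3,5-bis(methoxymethoxy)benzoate
Product: 17 methyl 2-(dimethoxymethyl)-3,5-bis(methoxymethoxy)-6-(3-methylbut-2-enyl)benzoate
Conditions: Bu3SnCH2CH=CMe2, Pd(PtBu3)2 (cat.), CsF, 1,4-dioxane, 90 °C
Reagents that add atoms: tributyl(3-methylbut-2-enyl)stannane, CCCC[Sn](CCCC)(CCCC)CC=C(C)C
Why: Stille coupling of an electron-rich, di-ortho-substituted aryl bromide; a bulky electron-rich phosphine on zerovalent palladium with CsF activation of tin is suited to hindered bromides, and reductive elimination at the less substituted allyl terminus should give the linear prenyl arene. Ester, acetal and MOM groups are inert.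

Step 11
Reactants: 17 methyl 2-(dimethoxymethyl)-3,5-bis(methoxymethoxy)-6-(3-methylbut-2-enyl)benzoate
Product: 18 sodium 2-(dimethoxymethyl)-3,5-bis(methoxymethoxy)-6-(3-methylbut-2-enyl)benzoate
Conditions: NaSEt, DMF, 90 °C; work-up at pH 8–9 without acidification, salt dried
Reagents that add atoms: sodium ethanethiolate, CC[S-].[Na+] (supplies the sodium counter-ion)
Why: The ester carbonyl is shielded by two ortho substituents, so it is cleaved by SN2 attack of ethanethiolate on the O-methyl group (nucleophilic dealkylation of hindered methyl esters) and not by saponification. The product is kept as the salt because the free acid would attack the adjacent acetal.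

Step 12
Reactants: 18 sodium 2-(dimethoxymethyl)-3,5-bis(methoxymethoxy)-6-(3-methylbut-2-enyl)benzoate; 10 4-bromo-3-(methoxymethoxy)-5-methyl-2-(trimethylsilyl)phenyl trifluoromethanesulfonate
Product: 20 [3-bromo-6-hydroxy-2-(methoxymethoxy)-4-methylphenyl][2-(dimethoxymethyl)-3,5-bis(methoxymethoxy)-6-(3-methylbut-2-enyl)phenyl]methanone, via aryne 19 (not isolated)
Conditions: CsF, THF, 125 °C (sealed tube); then aq NH4Cl
Reagents that add atoms: none
Why: CsF removes the silyl group of 10 and triflate departs, giving aryne 19; the carboxylate oxygen of 18 adds at C2', the aryne carbon remote from the MOM ether, because the inductively withdrawing C6' oxygen distorts the aryne and stabilises negative charge at the adjacent C1'. The C1' aryl anion, two atoms from the ester carbonyl just formed, attacks it in a 4-exo-trig closure to a four-membered alkoxide, which opens by expelling the C2' phenoxide, so C2'–O and C1'–C(=O) are both made and no ring remains in the product. The closest known reaction type is the CsF-induced insertion of arynes into the C–O bond of carboxylic acids to give ortho-hydroxyaryl ketones; here it is applied to a benzoate with two ortho substituents. No stereocentre is formed. The selectivity needed is regiochemical and is secured by the single alkoxy substituent next to the aryne bond, with bromine and methyl remote from it. The salt is used so that no acidic proton is at hand to quench the aryl anion to the plain aryl ester, the known competing path, and the high temperature likewise favours acyl shift over proton capture. Bromide, prenyl, acetal and MOM groups are inert to CsF, and the ortho-acyl phenoxide product is a poor nucleophile toward further aryne.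

Step 13
Reactants: 20 [3-bromo-6-hydroxy-2-(methoxymethoxy)-4-methylphenyl][2-(dimethoxymethyl)-3,5-bis(methoxymethoxy)-6-(3-methylbut-2-enyl)phenyl]methanone
Product: 21 2-(3-bromo-2,6-dihydroxy-4-methylbenzoyl)-4,6-dihydroxy-3-(3-methylbut-2-enyl)benzaldehyde (Pestalone C)
Conditions: 2 M aq HCl, MeOH/THF, 40 °C
Reagents that add atoms: water, O
Why: Acid hydrolysis should cleave the three aryl MOM acetals and the dimethyl acetal in one operation; dilute acid at moderate temperature is the usual way to unmask MOM-protected prenylphenols without closing the prenyl group onto the neighbouring hydroxyl. No base is used once the aldehyde is free.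

## Compound list

1 | 2-bromo-3-methylphenol | Cc1cccc(O)c1Br | starting material
2 | 2-bromo-1-(methoxymethoxy)-3-methylbenzene | COCOc1cccc(C)c1Br | intermediate
3 | 2-[4-bromo-3-(methoxymethoxy)-5-methylphenyl]-4,4,5,5-tetramethyl-1,3,2-dioxaborolane | COCOc1cc(B2OC(C)(C)C(C)(C)O2)cc(C)c1Br | intermediate (not isolated)
4 | 4-bromo-3-(methoxymethoxy)-5-methylphenol | COCOc1cc(O)cc(C)c1Br | intermediate
5 | 4-bromo-3-(methoxymethoxy)-5-methylphenyl N-isopropylcarbamate | COCOc1cc(OC(=O)NC(C)C)cc(C)c1Br | intermediate
6 | 4-bromo-3-(methoxymethoxy)-5-methylphenyl N-(tert-butyldimethylsilyl)-N-isopropylcarbamate | COCOc1cc(OC(=O)N(C(C)C)[Si](C)(C)C(C)(C)C)cc(C)c1Br | intermediate (not isolated)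
7 | 4-bromo-3-(methoxymethoxy)-5-methyl-2-(trimethylsilyl)phenyl N-(tert-butyldimethylsilyl)-N-isopropylcarbamate | COCOc1c(Br)c(C)cc(OC(=O)N(C(C)C)[Si](C)(C)C(C)(C)C)c1[Si](C)(C)C | intermediate (not isolated)
8 | 4-bromo-3-(methoxymethoxy)-5-methyl-2-(trimethylsilyl)phenyl N-isopropylcarbamate | COCOc1c(Br)c(C)cc(OC(=O)NC(C)C)c1[Si](C)(C)C | intermediate
9 | 4-bromo-3-(methoxymethoxy)-5-methyl-2-(trimethylsilyl)phenol | COCOc1c(Br)c(C)cc(O)c1[Si](C)(C)C | intermediate (not isolated)
10 | 4-bromo-3-(methoxymethoxy)-5-methyl-2-(trimethylsilyl)phenyl trifluoromethanesulfonate | COCOc1c(Br)c(C)cc(OS(=O)(=O)C(F)(F)F)c1[Si](C)(C)C | intermediate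
11 | methyl 3,5-dihydroxybenzoate | COC(=O)c1cc(O)cc(O)c1 | starting material
12 | [2,4-dihydroxy-6-(methoxycarbonyl)benzylidene]dimethylammonium chloride | COC(=O)c1cc(O)cc(O)c1C=[N+](C)C.[Cl-] | intermediate (not isolated)
13 | methyl 2-formyl-3,5-dihydroxybenzoate | COC(=O)c1cc(O)cc(O)c1C=O | intermediate
14 | methyl 2-bromo-6-formyl-3,5-dihydroxybenzoate | COC(=O)c1c(Br)c(O)cc(O)c1C=O | intermediate
15 | methyl 2-bromo-6-formyl-3,5-bis(methoxymethoxy)benzoate | COCOc1cc(OCOC)c(C=O)c(C(=O)OC)c1Br | intermediate
16 | methyl 2-bromo-6-(dimethoxymethyl)-3,5-bis(methoxymethoxy)benzoate | COCOc1cc(OCOC)c(C(OC)OC)c(C(=O)OC)c1Br | intermediate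
17 | methyl 2-(dimethoxymethyl)-3,5-bis(methoxymethoxy)-6-(3-methylbut-2-enyl)benzoate | COCOc1cc(OCOC)c(C(OC)OC)c(C(=O)OC)c1CC=C(C)C | intermediate
18 | sodium 2-(dimethoxymethyl)-3,5-bis(methoxymethoxy)-6-(3-methylbut-2-enyl)benzoate | COCOc1cc(OCOC)c(C(OC)OC)c(C(=O)[O-])c1CC=C(C)C.[Na+] | intermediate
19 | 4-bromo-3-(methoxymethoxy)-5-methyl-1,2-didehydrobenzene (aryne) | COCOC1=C(Br)C(C)=CC#C1 | intermediate (not isolated)
20 | [3-bromo-6-hydroxy-2-(methoxymethoxy)-4-methylphenyl][2-(dimethoxymethyl)-3,5-bis(methoxymethoxy)-6-(3-methylbut-2-enyl)phenyl]methanone | CC(C)=CCc1c(OCOC)cc(OCOC)c(C(OC)OC)c1C(=O)c1c(O)cc(C)c(Br)c1OCOC | intermediate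
21 | 2-(3-bromo-2,6-dihydroxy-4-methylbenzoyl)-4,6-dihydroxy-3-(3-methylbut-2-enyl)benzaldehyde (Pestalone C) | CC(C)=CCc1c(O)cc(O)c(C=O)c1C(=O)c1c(O)cc(C)c(Br)c1O | target

## Step count and least certain steps

Total: 13 steps. Longest linear sequence: 8 steps (steps 6 to 13); the ring B branch is 5 steps before the union.

**Step 12 (key step).** The acyl shift onto a carbonyl shielded by two ortho substituents may be slower than proton capture by the aryl anion from the medium, so the reaction may stop at O-arylation. Excess aryne may also arylate the product phenoxide or undergo an ene reaction with the prenyl alkene. The fallback separates the two bond formations; it sets out from 18 and 10 and returns at 20. The carboxylate 18 is O-arylated by the aryne from 10 (CsF, MeCN, rt, one equivalent of tert-butanol as proton donor, aq NH4Cl work-up), the known aryne esterification of carboxylates. This should give the aryl ester 4-bromo-3-(methoxymethoxy)-5-methylphenyl 2-(dimethoxymethyl)-3,5-bis(methoxymethoxy)-6-(3-methylbut-2-enyl)benzoate F1. F1 is then treated with LiN(iPr)2 in THF at −78 °C, warmed to 0 °C and quenched with aq NH4Cl. The C1'–H between the acyloxy and MOM oxygens is removed, and the aryllithium, with a lithium counter-ion and no proton source or aryne present, undergoes anionic ortho-Fries rearrangement to the phenoxide of 20.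

**Step 4.** LiN(iPr)2 may metalate the N-silylated carbamate incompletely, the N-silyl group may be lost before metalation, or the lithiated carbamate may undergo carbamoyl migration or bromine scrambling. The fallback uses a tertiary carbamate, for which LiN(iPr)2 lithiation with in-flask silylation is directly established, and a reductive instead of an eliminative cleavage. It sets out from 4 and returns at 9, which is triflated to 10 as in the second stage of step 5. Phenol 4 is carbamoylated (Et2NCOCl, K2CO3, MeCN) to 4-bromo-3-(methoxymethoxy)-5-methylphenyl N,N-diethylcarbamate F2. F2 is silylated (LiN(iPr)2, Me3SiCl, THF, −78 °C) to 4-bromo-3-(methoxymethoxy)-5-methyl-2-(trimethylsilyl)phenyl N,N-diethylcarbamate F3. F3 is cleaved with Cp2Zr(H)Cl in THF at rt to the silyl phenol 9.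

**Step 10.** Coupling through the substituted allyl terminus would give the 1,1-dimethylallyl isomer, and slow oxidative addition at the hindered bromide would lead to reduction of the C–Br bond. The fallback removes the allyl regiochemistry question; it sets out from 16 and returns at 17. Stille coupling of 16 with allyltributylstannane (Pd(PPh3)4, DMF, 90 °C) should give methyl 2-(dimethoxymethyl)-3,5-bis(methoxymethoxy)-6-(prop-2-enyl)benzoate F4. Cross-metathesis of F4 with 2-methylbut-2-ene (second-generation Grubbs catalyst, CH2Cl2, 40 °C) then installs the two methyl groups and gives 17.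

**Step 7.** Substitution at C4 between the two hydroxyls, or twofold bromination, may compete, because the free resorcinol activates both open positions. The fallback brominates the diether, where the carbon between two MOM ethers is shielded and substitution para to an alkoxy group beside the ester is the established pattern of 3,5-dialkoxybenzoates. It sets out from 13 and returns at 15. Aldehyde 13 is first protected (MOMCl, iPr2NEt, CH2Cl2) as methyl 2-formyl-3,5-bis(methoxymethoxy)benzoate F5, and F5 is brominated with NBS in MeCN at rt to give 15.

**Step 13.** Acid-catalysed addition of the C5 hydroxyl to the prenyl alkene (chroman formation) may accompany slow cleavage of the hindered MOM ethers. The fallback releases the aldehyde and the phenols separately and cleaves the MOM ethers by silyl transfer instead of protic hydrolysis; it sets out from 20 and returns at 21. The acetal of 20 is hydrolysed under buffered conditions (PPTS, acetone/H2O, rt) to 2-[3-bromo-6-hydroxy-2-(methoxymethoxy)-4-methylbenzoyl]-4,6-bis(methoxymethoxy)-3-(3-methylbut-2-enyl)benzaldehyde F6. Me3SiOTf and 2,2'-bipyridyl in CH2Cl2 at 0 °C then convert the aryl MOM ethers of F6 into aryl silyl ethers and silylate the free C2' phenol, giving 2-[3-bromo-4-methyl-2,6-bis(trimethylsilyloxy)benzoyl]-3-(3-methylbut-2-enyl)-4,6-bis(trimethylsilyloxy)benzaldehyde F7. F7 is hydrolysed to 21 on aqueous work-up.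

## Further compounds

F1 | step 12 | 4-bromo-3-(methoxymethoxy)-5-methylphenyl 2-(dimethoxymethyl)-3,5-bis(methoxymethoxy)-6-(3-methylbut-2-enyl)benzoate | CC(C)=CCc1c(OCOC)cc(OCOC)c(C(OC)OC)c1C(=O)Oc1cc(C)c(Br)c(OCOC)c1
F2 | step 4 | 4-bromo-3-(methoxymethoxy)-5-methylphenyl N,N-diethylcarbamate | CCN(CC)C(=O)Oc1cc(C)c(Br)c(OCOC)c1
F3 | step 4 | 4-bromo-3-(methoxymethoxy)-5-methyl-2-(trimethylsilyl)phenyl N,N-diethylcarbamate | CCN(CC)C(=O)Oc1cc(C)c(Br)c(OCOC)c1[Si](C)(C)C
F4 | step 10 | methyl 2-(dimethoxymethyl)-3,5-bis(methoxymethoxy)-6-(prop-2-enyl)benzoate | COCOc1cc(OCOC)c(C(OC)OC)c(C(=O)OC)c1CC=C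
F5 | step 7 | methyl 2-formyl-3,5-bis(methoxymethoxy)benzoate | COCOc1cc(OCOC)c(C=O)c(C(=O)OC)c1
F6 | step 13 | 2-[3-bromo-6-hydroxy-2-(methoxymethoxy)-4-methylbenzoyl]-4,6-bis(methoxymethoxy)-3-(3-methylbut-2-enyl)benzaldehyde | CC(C)=CCc1c(OCOC)cc(OCOC)c(C=O)c1C(=O)c1c(O)cc(C)c(Br)c1OCOC
F7 | step 13 | 2-[3-bromo-4-methyl-2,6-bis(trimethylsilyloxy)benzoyl]-3-(3-methylbut-2-enyl)-4,6-bis(trimethylsilyloxy)benzaldehyde | CC(C)=CCc1c(O[Si](C)(C)C)cc(O[Si](C)(C)C)c(C=O)c1C(=O)c1c(O[Si](C)(C)C)cc(C)c(Br)c1O[Si](C)(C)C
A1 | alternative 1 | 3-methylcyclobut-2-en-1-one | CC1=CC(=O)C1
A2 | alternative 1 | ring A propargylic siloxyalkyne, 1-[2-(tert-butyldimethylsilyloxymethyl)-3,5-bis(methoxymethoxy)-6-(3-methylbut-2-enyl)phenyl]-1-(tert-butyldimethylsilyloxy)-3-(triisopropylsilyloxy)prop-2-yne (racemic) | CC(C)=CCc1c(OCOC)cc(OCOC)c(CO[Si](C)(C)C(C)(C)C)c1C(O[Si](C)(C)C(C)(C)C)C#CO[Si](C(C)C)(C(C)C)C(C)C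
A3 | alternative 1 | diarylmethanol silyl ether with ring B as the 2-hydroxy-4-methyl-6-(triisopropylsilyloxy)phenyl group (racemic) | CC(C)=CCc1c(OCOC)cc(OCOC)c(CO[Si](C)(C)C(C)(C)C)c1C(O[Si](C)(C)C(C)(C)C)c1c(O)cc(C)cc1O[Si](C(C)C)(C(C)C)C(C)C
A4 | alternative 2 | methyl 8-[3-bromo-2,6-bis(methoxymethoxy)-4-methylphenyl]-6-(3-methylbut-2-enyl)-3,5,7,8-tetraoxooctanoate (racemic, enolisable) | COC(=O)CC(=O)CC(=O)C(CC=C(C)C)C(=O)C(=O)c1c(OCOC)cc(C)c(Br)c1OCOC
A5 | alternative 2 | methyl 6-[3-bromo-2,6-bis(methoxymethoxy)-4-methylbenzoyl]-2,4-dihydroxy-5-(3-methylbut-2-enyl)benzoate | COC(=O)c1c(O)cc(O)c(CC=C(C)C)c1C(=O)c1c(OCOC)cc(C)c(Br)c1OCOC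
A6 | alternative 3 | 1-methoxy-7-methyl-1,3-bis(trimethylsilyloxy)octa-1,3,6-triene | COC(O[Si](C)(C)C)=CC(O[Si](C)(C)C)=CCC=C(C)C
A7 | alternative 3 | methyl 4-[3-bromo-2,6-bis(methoxymethoxy)-4-methylphenyl]-4-(tert-butyldimethylsilyloxy)but-2-ynoate (racemic) | COC(=O)C#CC(O[Si](C)(C)C(C)(C)C)c1c(OCOC)cc(C)c(Br)c1OCOC
A8 | alternative 3 | methyl 6-{[3-bromo-2,6-bis(methoxymethoxy)-4-methylphenyl](tert-butyldimethylsilyloxy)methyl}-2,4-dihydroxy-5-(3-methylbut-2-enyl)benzoate (racemic) | COC(=O)c1c(O)cc(O)c(CC=C(C)C)c1C(O[Si](C)(C)C(C)(C)C)c1c(OCOC)cc(C)c(Br)c1OCOC
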